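Whatever the free base does with the acid set free, each electrophile charged stays accounted for: it is still there, or it sits in target, or it sits in homo dimer.

| setting | autumn | dusk |
|---|---|---|
| electrophile | 0.30 M | 0.30 M |
| free base | 0.600 M | 1.20 M |
| protonated nucleophile | 0.300 M | 0.300 M |
| time | 30 h | 30 h |

    acid set free + free base ⇌ salt of the base, settled at all times (K1 = 4080 M⁻¹)
    nucleophile + acid set free ⇌ protonated nucleophile, settled at all times (K2 = 4200 M⁻¹)
    2 electrophile → homo dimer (k3 = 0.503 M⁻¹ h⁻¹)
    electrophile + nucleophile → acid set free + target (k4 = 1.55 M⁻¹ h⁻¹)

- percentages count the electrophile that a species holds: one homo dimer counts as two
- a step written with two of one species runs at k times the square of its concentration and takes two of it each time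
- run time (autumn): 30 h

- part of the electrophile that has reacted at the end, autumn
- part of the electrophile that has reacted at the end, dusk
- what raising the concentration of free base from its lowest to its highest value here does to the part of the electrophile that has reacted (changes below 5 percentage points count as none) (no change / it falls / it rises)

I looked for one number and began with the homo dimer step, whose rate holds neither free base nor nucleophile. At the charged electrophile its first half-life is 3.31 h, and the run of 30 h is longer. Their ratio is 9.05: the turnover count N, the number of first half-lives of that step that fit into the run. That step alone leaves the charge divided by one plus N, which is 9.95 % of the electrophile, and the coupling with nucleophile takes electrophile on top. So I committed to more than 90.1 % reacted, in autumn and at dusk alike.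

Was one number enough? For a floor it was, but not for the trend: N leaves 9.9 percentage points above the floor, more than the 5 points that count as a change, so I left the trend open.

Where I gave a floor, the forecast gave 98.2 % for autumn, 99.2 % for dusk and no change, with the ground: “Both runs are essentially finished”.

The simulation gave 98.2 % for autumn and 99.3 % for dusk, both above the floor, and a change of 1 point, which counts as no change. The autumn flask read at 8.0 h has a count of 2.41, so a floor of 70.7 %, and it showed 86.4 %. In autumn, just after the start, coupling used electrophile at 1.0 times the rate of the dimer step, and at 1.89 h at 1.3 times. At 30.0 h the autumn flask held 1.75 % of its electrophile, the limiting reagent, with 57.5 % in target and 40.7 % in homo dimer.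

The constants were drawn at random within sensible limits; the run is a simulation.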